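**Plan**
- Retrosynthesis: the stilbene C=C is cut first (ring A aldehyde plus a resorcinol benzylphosphonate). Then the C3–C3a bond of the dihydrofuran is cut and ring A is re-attached to the exocyclic carbon, which gives a flavanone. Then the C2–aryl bond is cut (chromone plus arylboronic acid), and last the pyranone ring (o-hydroxyacetophenone plus a one-carbon unit).
- Enabling feature: the five-membered ring O1–C2–C3–C3a–C7a carries the guaiacyl ring on C2 and a one-carbon group (CH2OH) on C3. It is therefore the ring-contracted isomer of a 2-arylchroman-4-one whose ring A carbon sits on the carbonyl carbon C4; a 1,2-shift of ring A from C4 to C3 makes C4 the exocyclic carbon.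
- Forward order: ring A acetophenone, chromone (pyranone ring), flavanone (C2–aryl bond), ring contraction (dihydrofuran ring), diol, aldehyde, stilbene, free phenols.
- Stereochemistry: C2 (R) comes from a ligand-controlled conjugate addition. C3 (S in the target) is relayed from C2 in the ring contraction (trans). The E alkene comes from the phosphonate olefination.

Key step: step 6

Assumption: the (S)-pyridine–oxazoline ligand is taken to deliver the 2R flavanone (same facial sense as on cyclic enones); should the sense be opposite, its enantiomer is used with no other change.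

**Route**

Step 1
Reactants: 1 methyl 4-hydroxy-3-iodo-5-methoxybenzoate
Product: 3 methyl 3-acetyl-4-hydroxy-5-methoxybenzoate, via aryl enol ether 2 (not isolated)
Conditions: tributyl(1-ethoxyvinyl)stannane, PdCl2(PPh3)2 (5 mol%), toluene, 100 °C; then 2 M HCl, THF, rt
Reagents that add atoms: tributyl(1-ethoxyvinyl)stannane CCCC[Sn](CCCC)(CCCC)C(=C)OCC; water O
Why: Stille coupling of the aryl iodide with the α-ethoxyvinylstannane is a standard masked acetylation that tolerates the free ortho phenol and the ester, and the enol ether hydrolyses in dilute acid to the methyl ketone.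

Step 2
Reactants: 3 methyl 3-acetyl-4-hydroxy-5-methoxybenzoate
Product: 5 methyl 8-methoxy-4-oxo-4H-chromene-6-carboxylate, via enaminone 4 (not isolated)
Conditions: Me2NCH(OMe)2, toluene, 100 °C; then conc. HCl, CH2Cl2, 40 °C
Reagents that add atoms: N,N-dimethylformamide dimethyl acetal COC(OC)N(C)C
Why: Condensation of the methyl ketone with the amide acetal gives the enaminone, and acid then drives intramolecular conjugate addition of the phenol with loss of dimethylamine, the usual enaminone route to 2,3-unsubstituted chromones.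

Step 3
Reactants: 6 2-methoxy-4-(4,4,5,5-tetramethyl-1,3,2-dioxaborolan-2-yl)phenol
Product: 7 2-methoxy-4-(4,4,5,5-tetramethyl-1,3,2-dioxaborolan-2-yl)phenyl methanesulfonate
Conditions: MsCl, Et3N, CH2Cl2, 0 °C → rt
Reagents that add atoms: methanesulfonyl chloride CS(=O)(=O)Cl
Why: O-Sulfonylation of a phenol is routine and leaves the pinacol boronate alone, and the mesylate is chosen because it is electron-withdrawing and resists acid, hydride and mild oxidants.

Step 4
Reactants: 7 2-methoxy-4-(4,4,5,5-tetramethyl-1,3,2-dioxaborolan-2-yl)phenyl methanesulfonate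
Product: 8 [3-methoxy-4-(methylsulfonyloxy)phenyl]boronic acid
Conditions: NaIO4, NH4OAc, acetone/H2O, rt
Reagents that add atoms: water O
Why: Periodate glycol cleavage of the pinacol released in the hydrolysis equilibrium pulls the boronate ester over to the free boronic acid needed for transmetalation, and the aryl mesylate is inert to periodate.

Step 5
Reactants: 5 methyl 8-methoxy-4-oxo-4H-chromene-6-carboxylate; 8 [3-methoxy-4-(methylsulfonyloxy)phenyl]boronic acid
Product: 9 methyl (2R)-8-methoxy-2-[3-methoxy-4-(methylsulfonyloxy)phenyl]-4-oxochromane-6-carboxylate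
Conditions: Pd(OCOCF3)2 (5 mol%), (S)-4-tert-butyl-2-(pyridin-2-yl)-4,5-dihydrooxazole (6 mol%), NH4PF6 (30 mol%), H2O (5 equiv), ClCH2CH2Cl, 60 °C
Reagents that add atoms: none
Why: In this asymmetric conjugate addition of an arylboronic acid to a chromone under divalent palladium catalysis, the aryl–palladium species inserts the C2=C3 bond on the face left open by the tert-butyl group of the ligand and water protonates the palladium enolate, so C2 (R) is set by catalyst control while ester and aryl sulfonate are tolerated because palladium stays divalent.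

Step 6
Reactants: 9 methyl (2R)-8-methoxy-2-[3-methoxy-4-(methylsulfonyloxy)phenyl]-4-oxochromane-6-carboxylate
Product: 13 dimethyl (2R,3R)-7-methoxy-2-[3-methoxy-4-(methylsulfonyloxy)phenyl]-2,3-dihydro-1-benzofuran-3,5-dicarboxylate, via methyl enol ether 10 (not isolated), via trans iodane 11 (not isolated), via trimethyl orthoester 12 (not isolated)
Conditions: PhI(OAc)2 (1.3 equiv), conc. H2SO4, HC(OMe)3, rt; then aq. NaHCO3
Reagents that add atoms: trimethyl orthoformate COC(OC)OC; water O
Why: Acid and the orthoformate turn the ketone into enol ether 10, which the electrophilic trivalent iodine reagent attacks at C3 on the face opposite the C2 aryl group while methanol caps C4 (iodane 11); ring A then shifts from C4 to C3 as iodobenzene leaves, and the dimethoxycarbenium ion is trapped as orthoester 12, which hydrolyses to the methyl ester on work-up. This is the known oxidative ring contraction of flavanones to methyl trans-2-aryl-2,3-dihydrobenzofuran-3-carboxylates by trivalent iodine reagents in trimethyl orthoformate, a semipinacol-type 1,2-aryl shift. The five-membered ring is not closed end to end but arises by contraction of the pyranone through a bridged phenonium-like transition state in which C3–C3a forms as C4–C4a breaks. C2 is not touched and controls C3, because anti attack of iodine followed by migration with inversion places the ester carbon trans to the aryl group, which is also the thermodynamic arrangement of this epimerisable ester. The step needs ring A to migrate in preference to the guaiacyl ring (isoflavone pathway) and to loss of the C2 proton (flavone pathway); the two methoxy groups on C4 push ring A, whose migrating carbon is ortho to the ring oxygen, whereas the mesyloxy group makes the guaiacyl ring a poor migrating group and disfavours positive charge at C2.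

Step 7
Reactants: 13 dimethyl (2R,3R)-7-methoxy-2-[3-methoxy-4-(methylsulfonyloxy)phenyl]-2,3-dihydro-1-benzofuran-3,5-dicarboxylate
Product: 14 4-[(2R,3S)-3,5-bis(hydroxymethyl)-7-methoxy-2,3-dihydro-1-benzofuran-2-yl]-2-methoxyphenyl methanesulfonate
Conditions: iBu2AlH (6 equiv), CH2Cl2, −78 → 0 °C; aq. KNaC4H4O6 (potassium sodium tartrate) work-up
Reagents that add atoms: none
Why: Hydride reduction with iBu2AlH takes the aryl and the alkyl methyl ester to primary alcohols at low temperature, should leave the aryl mesylate and the benzylic C2–O bond alone, and involves no base that could epimerise C3.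

Step 8
Reactants: 14 4-[(2R,3S)-3,5-bis(hydroxymethyl)-7-methoxy-2,3-dihydro-1-benzofuran-2-yl]-2-methoxyphenyl methanesulfonate
Product: 15 4-[(2R,3S)-5-formyl-3-(hydroxymethyl)-7-methoxy-2,3-dihydro-1-benzofuran-2-yl]-2-methoxyphenyl methanesulfonate
Conditions: MnO2 (activated, 15 equiv), CH2Cl2, rt
Reagents that add atoms: none
Why: Activated MnO2 oxidises benzylic alcohols but not saturated primary alcohols, so only the hydroxymethyl group on ring A should become the aldehyde.

Step 9
Reactants: 16 3,5-dihydroxybenzyl alcohol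
Product: 17 tert-butyl{[3,5-bis(tert-butyldimethylsilyloxy)phenyl]methoxy}dimethylsilane
Conditions: TBSCl (3.5 equiv), imidazole, DMF, rt
Reagents that add atoms: tert-butyldimethylsilyl chloride CC(C)(C)[Si](C)(C)Cl
Why: Imidazole-promoted silylation in DMF silylates phenols and primary alcohols alike, so an excess of TBSCl should give the tris-silyl ether cleanly.

Step 10
Reactants: 17 tert-butyl{[3,5-bis(tert-butyldimethylsilyloxy)phenyl]methoxy}dimethylsilane
Product: 18 [3,5-bis(tert-butyldimethylsilyloxy)phenyl]methanol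
Conditions: camphorsulfonic acid (10 mol%), MeOH/CH2Cl2, 0 °C
Reagents that add atoms: none
Why: Under mild acid-catalysed methanolysis an alkyl TBS ether is cleaved much faster than an aryl TBS ether, which allows selective release of the benzylic alcohol.

Step 11
Reactants: 18 [3,5-bis(tert-butyldimethylsilyloxy)phenyl]methanol
Product: 19 1-(bromomethyl)-3,5-bis(tert-butyldimethylsilyloxy)benzene
Conditions: CBr4, PPh3, CH2Cl2, 0 °C
Reagents that add atoms: tetrabromomethane BrC(Br)(Br)Br
Why: The Appel reaction converts the primary benzylic alcohol into the bromide under neutral conditions that aryl silyl ethers survive.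

Step 12
Reactants: 19 1-(bromomethyl)-3,5-bis(tert-butyldimethylsilyloxy)benzene
Product: 20 diethyl [3,5-bis(tert-butyldimethylsilyloxy)benzyl]phosphonate
Conditions: P(OEt)3 (neat), 130 °C
Reagents that add atoms: triethyl phosphite CCOP(OCC)OCC
Why: The Michaelis–Arbuzov reaction of a benzylic bromide with triethyl phosphite gives the phosphonate, with volatile bromoethane leaving the mixture.

Step 13
Reactants: 15 4-[(2R,3S)-5-formyl-3-(hydroxymethyl)-7-methoxy-2,3-dihydro-1-benzofuran-2-yl]-2-methoxyphenyl methanesulfonate; 20 diethyl [3,5-bis(tert-butyldimethylsilyloxy)benzyl]phosphonate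
Product: 21 4-[(2R,3S)-5-{(E)-2-[3,5-bis(tert-butyldimethylsilyloxy)phenyl]ethenyl}-3-(hydroxymethyl)-7-methoxy-2,3-dihydro-1-benzofuran-2-yl]-2-methoxyphenyl methanesulfonate
Conditions: 20 (2.2 equiv), NaN(SiMe3)2 (2.1 equiv), THF, 0 °C; then 15, 0 °C → rt
Reagents that add atoms: none
Why: Horner–Wadsworth–Emmons olefination of an aromatic aldehyde with a benzylic phosphonate anion gives the E stilbene, the excess anion merely deprotonates the free alcohol, and keeping the hindered amide base in slight deficit to the phosphonate should spare the mesylate α-protons and the aryl silyl ethers.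

Step 14
Reactants: 21 4-[(2R,3S)-5-{(E)-2-[3,5-bis(tert-butyldimethylsilyloxy)phenyl]ethenyl}-3-(hydroxymethyl)-7-methoxy-2,3-dihydro-1-benzofuran-2-yl]-2-methoxyphenyl methanesulfonate
Product: 22 gnetofuran A, 5-{(E)-2-[(2R,3S)-2-(4-hydroxy-3-methoxyphenyl)-3-(hydroxymethyl)-7-methoxy-2,3-dihydro-1-benzofuran-5-yl]ethenyl}benzene-1,3-diol
Conditions: KOH, MeOH/THF/H2O (degassed), 50 °C, argon; then aq. NH4Cl
Reagents that add atoms: none
Why: Alkaline hydrolysis cleaves the aryl silyl ethers by attack at silicon and, more slowly, the aryl methanesulfonate by attack at sulfur, so one operation should free all three phenols while neither stereocentre is acidic and exclusion of oxygen protects the stilbene phenoxides.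

**Compound list**
1 | methyl 4-hydroxy-3-iodo-5-methoxybenzoate | COC(=O)c1cc(I)c(O)c(OC)c1 | starting material
2 | methyl 3-(1-ethoxyethenyl)-4-hydroxy-5-methoxybenzoate | COC(=O)c1cc(C(=C)OCC)c(O)c(OC)c1 | intermediate (not isolated)
3 | methyl 3-acetyl-4-hydroxy-5-methoxybenzoate | COC(=O)c1cc(C(C)=O)c(O)c(OC)c1 | intermediate
4 | methyl 3-[(E)-3-(dimethylamino)prop-2-enoyl]-4-hydroxy-5-methoxybenzoate | COC(=O)c1cc(C(=O)/C=C/N(C)C)c(O)c(OC)c1 | intermediate (not isolated)
5 | methyl 8-methoxy-4-oxo-4H-chromene-6-carboxylate | COC(=O)c1cc(OC)c2occc(=O)c2c1 | intermediate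
6 | 2-methoxy-4-(4,4,5,5-tetramethyl-1,3,2-dioxaborolan-2-yl)phenol | COc1cc(B2OC(C)(C)C(C)(C)O2)ccc1O | starting material
7 | 2-methoxy-4-(4,4,5,5-tetramethyl-1,3,2-dioxaborolan-2-yl)phenyl methanesulfonate | COc1cc(B2OC(C)(C)C(C)(C)O2)ccc1OS(C)(=O)=O | intermediate
8 | [3-methoxy-4-(methylsulfonyloxy)phenyl]boronic acid | COc1cc(B(O)O)ccc1OS(C)(=O)=O | intermediate
9 | methyl (2R)-8-methoxy-2-[3-methoxy-4-(methylsulfonyloxy)phenyl]-4-oxochromane-6-carboxylate | COc1cc([C@@H]2Oc3c(OC)cc(C(=O)OC)cc3C(=O)C2)ccc1OS(C)(=O)=O | intermediate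
10 | methyl (2R)-4,8-dimethoxy-2-[3-methoxy-4-(methylsulfonyloxy)phenyl]-2H-chromene-6-carboxylate | COc1cc([C@@H]2Oc3c(OC)cc(C(=O)OC)cc3C(OC)=C2)ccc1OS(C)(=O)=O | intermediate (not isolated)
11 | methyl (2S,3S)-3-[acetoxy(phenyl)-λ3-iodanyl]-4,4,8-trimethoxy-2-[3-methoxy-4-(methylsulfonyloxy)phenyl]chromane-6-carboxylate (iodine trans to the aryl group; C2 geometry as in 9, descriptor changed by priority only) | COc1cc([C@@H]2Oc3c(OC)cc(C(=O)OC)cc3C(OC)(OC)[C@H]2I(OC(C)=O)c4ccccc4)ccc1OS(C)(=O)=O | intermediate (not isolated)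
12 | methyl (2R,3R)-7-methoxy-2-[3-methoxy-4-(methylsulfonyloxy)phenyl]-3-(trimethoxymethyl)-2,3-dihydro-1-benzofuran-5-carboxylate | COc1cc([C@@H]2Oc3c(OC)cc(C(=O)OC)cc3[C@H]2C(OC)(OC)OC)ccc1OS(C)(=O)=O | intermediate (not isolated)
13 | dimethyl (2R,3R)-7-methoxy-2-[3-methoxy-4-(methylsulfonyloxy)phenyl]-2,3-dihydro-1-benzofuran-3,5-dicarboxylate (trans) | COc1cc([C@@H]2Oc3c(OC)cc(C(=O)OC)cc3[C@H]2C(=O)OC)ccc1OS(C)(=O)=O | intermediate
14 | 4-[(2R,3S)-3,5-bis(hydroxymethyl)-7-methoxy-2,3-dihydro-1-benzofuran-2-yl]-2-methoxyphenyl methanesulfonate | COc1cc([C@@H]2Oc3c(OC)cc(CO)cc3[C@H]2CO)ccc1OS(C)(=O)=O | intermediate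
15 | 4-[(2R,3S)-5-formyl-3-(hydroxymethyl)-7-methoxy-2,3-dihydro-1-benzofuran-2-yl]-2-methoxyphenyl methanesulfonate | COc1cc([C@@H]2Oc3c(OC)cc(C=O)cc3[C@H]2CO)ccc1OS(C)(=O)=O | intermediate
16 | 3,5-dihydroxybenzyl alcohol | OCc1cc(O)cc(O)c1 | starting material
17 | tert-butyl{[3,5-bis(tert-butyldimethylsilyloxy)phenyl]methoxy}dimethylsilane | CC(C)(C)[Si](C)(C)OCc1cc(O[Si](C)(C)C(C)(C)C)cc(O[Si](C)(C)C(C)(C)C)c1 | intermediate
18 | [3,5-bis(tert-butyldimethylsilyloxy)phenyl]methanol | OCc1cc(O[Si](C)(C)C(C)(C)C)cc(O[Si](C)(C)C(C)(C)C)c1 | intermediate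
19 | 1-(bromomethyl)-3,5-bis(tert-butyldimethylsilyloxy)benzene | BrCc1cc(O[Si](C)(C)C(C)(C)C)cc(O[Si](C)(C)C(C)(C)C)c1 | intermediate
20 | diethyl [3,5-bis(tert-butyldimethylsilyloxy)benzyl]phosphonate | CCOP(=O)(OCC)Cc1cc(O[Si](C)(C)C(C)(C)C)cc(O[Si](C)(C)C(C)(C)C)c1 | intermediate
21 | 4-[(2R,3S)-5-{(E)-2-[3,5-bis(tert-butyldimethylsilyloxy)phenyl]ethenyl}-3-(hydroxymethyl)-7-methoxy-2,3-dihydro-1-benzofuran-2-yl]-2-methoxyphenyl methanesulfonate | COc1cc([C@@H]2Oc3c(OC)cc(/C=C/c4cc(O[Si](C)(C)C(C)(C)C)cc(O[Si](C)(C)C(C)(C)C)c4)cc3[C@H]2CO)ccc1OS(C)(=O)=O | intermediate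
22 | gnetofuran A, 5-{(E)-2-[(2R,3S)-2-(4-hydroxy-3-methoxyphenyl)-3-(hydroxymethyl)-7-methoxy-2,3-dihydro-1-benzofuran-5-yl]ethenyl}benzene-1,3-diol | COc1cc([C@@H]2Oc3c(OC)cc(/C=C/c4cc(O)cc(O)c4)cc3[C@H]2CO)ccc1O | target

**Step count**
Total: 14 steps. Longest linear sequence: 8 steps from compound 1 (steps 1, 2, 5, 6, 7, 8, 13, 14).

**Steps most likely to fail**

Step 6. The guaiacyl ring may shift from C2 to C3, or the iodane may eliminate toward C2, faster than ring A migrates; in addition, the strong acid may reversibly open the pyranone and erode C2. The fallback sets out from 9 and comes back at 13, using a photochemical Wolff ring contraction in which only the carbonyl-bound ring A carbon can migrate. The lithium enolate of 9 (LiN(SiMe3)2, THF, −78 °C) is acylated with 2,2,2-trifluoroethyl trifluoroacetate to the 3-trifluoroacetyl flavanone F1, which is not isolated. Detrifluoroacetylative Regitz diazo transfer (methanesulfonyl azide, Et3N, wet MeCN) then gives the 3-diazo flavanone F2. Irradiation at 365 nm in MeOH should give the ring-contracted ketene F3, which adds methanol to give 13 together with the cis diester F4. NaOMe in MeOH at 0 °C equilibrates F4 to the trans diester 13.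

Step 5. Protodeboronation of the electron-poor boronic acid may outrun transmetalation, or facial discrimination at C2 may be poor for this 8-methoxy chromone. The fallback sets out from 3 and comes back at 9, forming the C2–O bond asymmetrically instead of the C2–aryl bond. The dianion of 3 (LiN(SiMe3)2, then Boc2O, THF, −78 → 0 °C) is C-acylated to the tert-butyl β-keto ester F5. Knoevenagel condensation (piperidine, AcOH, toluene, 4 Å sieves) with 4-formyl-2-methoxyphenyl methanesulfonate F6 (from vanillin, MsCl, Et3N) gives the alkylidene β-keto ester F7. Enantioselective intramolecular oxa-Michael addition, catalysed by N-[3,5-bis(trifluoromethyl)phenyl]-N'-(6'-methoxycinchonan-9-yl)thiourea (the quinine- or quinidine-derived pseudoenantiomer, whichever gives 2R), should give the 3-tert-butoxycarbonyl flavanone F8. TsOH in toluene at 80 °C removes the tert-butyl ester with decarboxylation to give 9.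

Step 14. Hydrolysis at sulfur may be slow, so that prolonged heating of the liberated 4-hydroxyphenyl phenoxide opens the dihydrofuran through a quinone methide or lets the stilbene phenoxides oxidise. The fallback sets out from 21 and comes back at 22, taking the mesylate off at low temperature by elimination instead of hydrolysis. LiN(iPr)2 (excess, THF, −78 → 0 °C) deprotonates the mesyl methyl group and expels sulfene, which should give the bis-silyl phenol F9. Bu4NF buffered with AcOH (THF, 0 °C) then removes both silyl groups to give 22.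

**Further compounds**
F1 | step 6 | methyl (2R)-8-methoxy-2-[3-methoxy-4-(methylsulfonyloxy)phenyl]-4-oxo-3-(trifluoroacetyl)chromane-6-carboxylate (C3 epimers or enol) | COc1cc([C@@H]2Oc3c(OC)cc(C(=O)OC)cc3C(=O)C2C(=O)C(F)(F)F)ccc1OS(C)(=O)=O
F2 | step 6 | methyl (2S)-3-diazo-8-methoxy-2-[3-methoxy-4-(methylsulfonyloxy)phenyl]-4-oxochromane-6-carboxylate (C2 geometry as in 9) | COc1cc([C@@H]2Oc3c(OC)cc(C(=O)OC)cc3C(=O)C2=[N+]=[N-])ccc1OS(C)(=O)=O
F3 | step 6 | methyl 7-methoxy-2-[3-methoxy-4-(methylsulfonyloxy)phenyl]-3-(oxomethylidene)-2,3-dihydro-1-benzofuran-5-carboxylate (ketene, C2 geometry as in 9) | COc1cc([C@@H]2Oc3c(OC)cc(C(=O)OC)cc3C2=C=O)ccc1OS(C)(=O)=O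
F4 | step 6 | dimethyl (2R,3S)-7-methoxy-2-[3-methoxy-4-(methylsulfonyloxy)phenyl]-2,3-dihydro-1-benzofuran-3,5-dicarboxylate (cis) | COc1cc([C@@H]2Oc3c(OC)cc(C(=O)OC)cc3[C@@H]2C(=O)OC)ccc1OS(C)(=O)=O
F5 | step 5 | methyl 3-(3-tert-butoxy-3-oxopropanoyl)-4-hydroxy-5-methoxybenzoate | COC(=O)c1cc(C(=O)CC(=O)OC(C)(C)C)c(O)c(OC)c1
F6 | step 5 | 4-formyl-2-methoxyphenyl methanesulfonate | COc1cc(C=O)ccc1OS(C)(=O)=O
F7 | step 5 | methyl 3-{2-(tert-butoxycarbonyl)-3-[3-methoxy-4-(methylsulfonyloxy)phenyl]prop-2-enoyl}-4-hydroxy-5-methoxybenzoate (E/Z mixture) | COC(=O)c1cc(C(=O)C(=Cc2ccc(OS(C)(=O)=O)c(OC)c2)C(=O)OC(C)(C)C)c(O)c(OC)c1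
F8 | step 5 | 3-tert-butyl 6-methyl (2R)-8-methoxy-2-[3-methoxy-4-(methylsulfonyloxy)phenyl]-4-oxochromane-3,6-dicarboxylate (C3 epimers or enol) | COc1cc([C@@H]2Oc3c(OC)cc(C(=O)OC)cc3C(=O)C2C(=O)OC(C)(C)C)ccc1OS(C)(=O)=O
F9 | step 14 | 4-[(2R,3S)-5-{(E)-2-[3,5-bis(tert-butyldimethylsilyloxy)phenyl]ethenyl}-3-(hydroxymethyl)-7-methoxy-2,3-dihydro-1-benzofuran-2-yl]-2-methoxyphenol | COc1cc([C@@H]2Oc3c(OC)cc(/C=C/c4cc(O[Si](C)(C)C(C)(C)C)cc(O[Si](C)(C)C(C)(C)C)c4)cc3[C@H]2CO)ccc1O
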